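A direct plan would cut the C3–C1′ biaryl bond: a 3-iodo-5,7-bis(methoxymethoxy)-6-prenylchromone A1 would be joined by Suzuki–Miyaura coupling to a MOM-protected chromenyl pinacol boronate A2, and the tris-MOM isoflavone A3 would be deprotected with acid.
Its weakest points would be:
- The approach to A1: about seven linear steps, in which two directed metalations, a C–H borylation/oxidation and a temporary acetal (on, then off) are spent only to place one prenyl, one acetyl and one free OH on a benzene ring.
- The approach to A2: the pyran ring is made saturated and then dehydrogenated with a quinone, and a bromine is introduced only to be exchanged for boron. These redox and handle steps build no skeletal bond.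
- The late cross-coupling: an electron-rich, ortho-alkoxy aryl boronate (prone to protodeboronation) must meet a hindered, base-sensitive 3-iodochromone next to C4=O, with the material of both lines at stake.

**Retrosynthetic overview**
1. Target 18 ⇐ acetal removal ⇐ isoflavone 17 ⇐ thermal para-Claisen–Cope/cyclodehydration of formyl ketone 14. This forms O1–C2 and C6–C1″, so the γ-pyrone C ring closes last.
2. 14 ⇐ Lewis-acid 1,2-aroyl shift of chalcone epoxide 13. This makes the C3–C4 bond and turns the 1,3-diaryl C3 chain into the 1,2-diaryl isoflavonoid chain. The feature used is that C3 carries the 2′,4′-dioxygenated B ring (pyran O para, 2′-O ortho), which stabilises the benzylic cation the acyl group migrates to.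
3. 13 ⇐ nucleophilic epoxidation ⇐ aldol union of ketone 4 (two steps from phloroacetophenone, which already holds all three A-ring oxygens and C4) with chromene aldehyde 11 (four steps from resorcinol).
4. Ring order: A ring bought; dimethylpyran ring on the B unit first (its alkene comes from a chromanone carbonyl, with no quinone dehydrogenation); C ring last.
5. No halogen, boron or Pd union is needed. The O-prenyl ether is both the protecting group of O1 and the latent 6-prenyl group, so the 6- versus 8-prenyl question is settled by the mechanism.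

Key step: step 9

Remark on the chemistry: the target has no stereocentre and no stereogenic double bond, so no enantiocontrol is needed. The stereo-elements on the way (E-enone 12, racemic trans-epoxide 13, racemic 14–16) are all erased before the target.

**Fragment A**

Step 1
Reactants: 1 2,4,6-trihydroxyacetophenone
Product: 2 1-[2,4-bis(ethoxymethoxy)-6-hydroxyphenyl]ethan-1-one
Conditions: EtOCH2Cl (2.2 equiv), i-Pr2NEt, CH2Cl2, 0 °C → rt
Reagents that add atoms: chloromethyl ethyl ether, CCOCCl
Why: Acetalisation of the two more acidic, non-chelated phenols should stop at the bis-ether because the third OH is hydrogen-bonded to the acetyl group.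

Step 2
Reactants: 2; 3 prenyl bromide (1-bromo-3-methylbut-2-ene)
Product: 4 1-{2,4-bis(ethoxymethoxy)-6-[(3-methylbut-2-en-1-yl)oxy]phenyl}ethan-1-one
Conditions: K2CO3, DMF, rt → 50 °C
Reagents that add atoms: none
Why: Williamson O-alkylation of the remaining phenol gives the aryl prenyl ether, which serves as base-stable protection of the future O1 and as the latent C-prenyl group.

**Fragment B**

Step 3
Reactants: 5 resorcinol; 6 3-methylbut-2-enoic acid
Product: 7 7-hydroxy-2,2-dimethylchroman-4-one
Conditions: P2O5/MeSO3H (Eaton's reagent), 70 °C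
Reagents that add atoms: none
Why: Friedel–Crafts acylation at the less hindered C4 of resorcinol followed by intramolecular oxa-Michael addition of the neighbouring OH closes the dimethylpyranone ring in the linear sense needed for the B unit.

Step 4
Reactants: 7
Product: 9 2,2-dimethyl-2H-chromen-7-ol, via 2,2-dimethylchromane-4,7-diol 8 (not isolated)
Conditions: NaBH4, THF/MeOH, 0 °C → rt; then 2 M aq HCl, rt (same pot)
Reagents that add atoms: none
Why: Hydride reduction gives the benzylic alcohol, whose acid-catalysed E1 dehydration is easy because the C4 cation is stabilised by the para 7-oxygen; this places the pyran alkene without an oxidant.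

Step 5
Reactants: 9
Product: 10 7-hydroxy-2,2-dimethyl-2H-chromene-6-carbaldehyde
Conditions: MgCl2, Et3N, (CH2O)n, MeCN, reflux
Reagents that add atoms: paraformaldehyde (as formaldehyde), C=O
Why: Casnati–Skattebøl magnesium-phenoxide ortho-formylation should go to C6, the less hindered ortho position (C8 lies between two oxygens), and the basic conditions leave the chromene alkene untouched; the formyl carbon is the future C3 of the isoflavone.

Step 6
Reactants: 10
Product: 11 7-(ethoxymethoxy)-2,2-dimethyl-2H-chromene-6-carbaldehyde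
Conditions: EtOCH2Cl, i-Pr2NEt, CH2Cl2, 0 °C → rt
Reagents that add atoms: chloromethyl ethyl ether, CCOCCl
Why: Acetal protection of the salicylaldehyde OH is needed so that this oxygen can neither open the later epoxide nor trap the later formyl group as a benzofuran.

**Union and end-game**

Step 7
Reactants: 4; 11
Product: 12 (E)-1-{2,4-bis(ethoxymethoxy)-6-[(3-methylbut-2-en-1-yl)oxy]phenyl}-3-[7-(ethoxymethoxy)-2,2-dimethyl-2H-chromen-6-yl]prop-2-en-1-one
Conditions: KOH, EtOH/H2O, rt
Reagents that add atoms: none
Why: Claisen–Schmidt aldol condensation of the methyl ketone with the non-enolisable aldehyde gives the E-chalcone by E1cB dehydration; ethers, acetals and both alkenes are stable to hydroxide.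

Step 8
Reactants: 12
Product: 13 {2,4-bis(ethoxymethoxy)-6-[(3-methylbut-2-en-1-yl)oxy]phenyl}{(2R*,3S*)-3-[7-(ethoxymethoxy)-2,2-dimethyl-2H-chromen-6-yl]oxiran-2-yl}methanone (racemic trans-epoxide)
Conditions: 30 % aq H2O2, 2 M aq NaOH, MeOH/THF, 0 °C → rt; base-washed work-up, used crude
Reagents that add atoms: hydrogen peroxide, OO
Why: Weitz–Scheffer nucleophilic epoxidation attacks only the electron-poor enone, so the prenyl and chromene alkenes are untouched; stepwise conjugate addition and ring closure gives the trans-epoxide as a racemate, and both stereocentres are erased later.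

Step 9
Reactants: 13
Product: 14 3-{2,4-bis(ethoxymethoxy)-6-[(3-methylbut-2-en-1-yl)oxy]phenyl}-2-[7-(ethoxymethoxy)-2,2-dimethyl-2H-chromen-6-yl]-3-oxopropanal (racemic, largely as its hydroxymethylene enol)
Conditions: BF3·OEt2 (0.2 equiv), CH2Cl2, −78 → −20 °C; Et3N quench; used crude
Reagents that add atoms: none
Why: BF3 coordinates the oxirane oxygen and the C–O bond at the carbon bearing the chromenyl ring ionises, this benzylic cation being stabilised by the para pyran oxygen and the ortho acetal oxygen; the aroyl group on the neighbouring carbon then shifts with its bonding pair to the cationic carbon while the carbon it leaves becomes the formyl group (Meinwald-type semipinacol rearrangement with 1,2-acyl migration). The closest known reaction is the BF3-mediated rearrangement of 2′-alkoxychalcone epoxides to α-formyl deoxybenzoins, the classical epoxide entry to isoflavones. No ring is closed; the one new stereocentre is racemic, enolisable and becomes sp2 in the next step, so it needs no control. The step needs regioselective opening at the chromenyl-bearing carbon (secured by the two donor oxygens), acyl rather than hydride migration (the established preference of chalcone oxides), and survival of the prenyl ether, the acetals and both alkenes (secured by a substoichiometric Lewis acid at low temperature, possible because this epoxide ionises very easily). In this one operation the chalcone skeleton becomes the isoflavonoid skeleton: the C3–C4 bond of the target is made and the former acetyl methyl carbon becomes the future C2.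

Step 10
Reactants: 14
Product: 17 5,7-bis(ethoxymethoxy)-3-[7-(ethoxymethoxy)-2,2-dimethyl-2H-chromen-6-yl]-6-(3-methylbut-2-en-1-yl)-4H-chromen-4-one, via 3-[2,4-bis(ethoxymethoxy)-6-hydroxy-3-(3-methylbut-2-en-1-yl)phenyl]-2-[7-(ethoxymethoxy)-2,2-dimethyl-2H-chromen-6-yl]-3-oxopropanal 15 (not isolated), via 5,7-bis(ethoxymethoxy)-3-[7-(ethoxymethoxy)-2,2-dimethyl-2H-chromen-6-yl]-2-hydroxy-6-(3-methylbut-2-en-1-yl)chroman-4-one 16 (not isolated)
Conditions: PhNEt2, 200 °C, Ar, sealed tube; amine removed by chromatography
Reagents that add atoms: none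
Why: A thermal para-Claisen–Cope rearrangement (two consecutive [3,3] shifts, O → ortho carbon → para carbon, as known for 2-prenyloxy-4,6-bis(alkoxymethoxy)aryl ketones) should move the prenyl group to the carbon between the two acetal oxygens and free exactly the phenol that then adds to the formyl group (6-exo-trig hemiacetal) and loses water, so the oxygen that closes the pyranone is by mechanism para to the prenyl group and only the 6-prenyl isoflavone can form.

Step 11
Reactants: 17
Product: 18 Krausianone 2, 5,7-dihydroxy-3-(7-hydroxy-2,2-dimethyl-2H-chromen-6-yl)-6-(3-methylbut-2-en-1-yl)-4H-chromen-4-one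
Conditions: 3 M aq HCl, MeOH/THF, 45 °C, monitored closely; NaHCO3 quench
Reagents that add atoms: none
Why: Acid-catalysed acetal exchange with methanol removes the three ethoxymethyl groups (the peri 5-O acetal first), and dilute acid at moderate temperature with early quench should keep the prenyl group from cyclising onto the neighbouring phenols.

**Compound list**
1 | 2,4,6-trihydroxyacetophenone | CC(=O)c1c(O)cc(O)cc1O | starting material
2 | 1-[2,4-bis(ethoxymethoxy)-6-hydroxyphenyl]ethan-1-one | CC(=O)c1c(O)cc(OCOCC)cc1OCOCC | intermediate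
3 | prenyl bromide | CC(C)=CCBr | starting material
4 | 1-{2,4-bis(ethoxymethoxy)-6-[(3-methylbut-2-en-1-yl)oxy]phenyl}ethan-1-one | CC(=O)c1c(OCC=C(C)C)cc(OCOCC)cc1OCOCC | intermediate
5 | resorcinol | Oc1cccc(O)c1 | starting material
6 | 3-methylbut-2-enoic acid | CC(C)=CC(=O)O | starting material
7 | 7-hydroxy-2,2-dimethylchroman-4-one | CC1(C)CC(=O)c2ccc(O)cc2O1 | intermediate
8 | 2,2-dimethylchromane-4,7-diol (racemic, not isolated) | CC1(C)CC(O)c2ccc(O)cc2O1 | intermediate
9 | 2,2-dimethyl-2H-chromen-7-ol | CC1(C)C=Cc2ccc(O)cc2O1 | intermediate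
10 | 7-hydroxy-2,2-dimethyl-2H-chromene-6-carbaldehyde | CC1(C)C=Cc2cc(C=O)c(O)cc2O1 | intermediate
11 | 7-(ethoxymethoxy)-2,2-dimethyl-2H-chromene-6-carbaldehyde | CCOCOc1cc2OC(C)(C)C=Cc2cc1C=O | intermediate
12 | (E)-chalcone from 4 and 11 | CCOCOc1cc2OC(C)(C)C=Cc2cc1/C=C/C(=O)c1c(OCC=C(C)C)cc(OCOCC)cc1OCOCC | intermediate
13 | trans-epoxide of 12 (racemic; one enantiomer drawn) | O=C(c1c(OCC=C(C)C)cc(OCOCC)cc1OCOCC)[C@H]1O[C@@H]1c1cc2C=CC(C)(C)Oc2cc1OCOCC | intermediate
14 | 3-aryl-2-chromenyl-3-oxopropanal with O-prenyl ether (racemic) | O=CC(c1cc2C=CC(C)(C)Oc2cc1OCOCC)C(=O)c1c(OCC=C(C)C)cc(OCOCC)cc1OCOCC | intermediate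
15 | 3-[2,4-bis(ethoxymethoxy)-6-hydroxy-3-prenylphenyl]-2-chromenyl-3-oxopropanal (racemic, not isolated) | O=CC(c1cc2C=CC(C)(C)Oc2cc1OCOCC)C(=O)c1c(O)cc(OCOCC)c(CC=C(C)C)c1OCOCC | intermediate
16 | 2-hydroxyisoflavanone hemiacetal (racemic diastereomer mixture, not isolated) | OC1Oc2cc(OCOCC)c(CC=C(C)C)c(OCOCC)c2C(=O)C1c1cc2C=CC(C)(C)Oc2cc1OCOCC | intermediate
17 | tris(ethoxymethyl) ether of Krausianone 2 | CCOCOc1cc2occ(-c3cc4C=CC(C)(C)Oc4cc3OCOCC)c(=O)c2c(OCOCC)c1CC=C(C)C | intermediate
18 | Krausianone 2 | CC(C)=CCc1c(O)cc2occ(-c3cc4c(cc3O)OC(C)(C)C=C4)c(=O)c2c1O | target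

**Count**
Total steps: 11. Longest linear sequence: 9 (steps 3–11, from resorcinol).

**Steps most likely to fail**

Step 10. The first [3,3] intermediate may tautomerise to the ortho (1,1-dimethylallyl) phenol before the Cope shift, or the β-keto aldehyde may lose its formyl group at 200 °C before the phenol is freed. The fallback separates the sigmatropic step from the ring closure and sets out from 4. Heating 4 in PhNEt2 at 200 °C should give 1-[2,4-bis(ethoxymethoxy)-6-hydroxy-3-(3-methylbut-2-en-1-yl)phenyl]ethan-1-one F1. Allyl bromide/K2CO3 would give its allyl ether F2. Claisen–Schmidt condensation with 11 would give the (E)-chalcone F3, alkaline H2O2 the racemic trans-epoxide F4, and BF3·OEt2 the O-allyl formyl ketone F5. Pd(PPh3)4/morpholine would then remove the allyl group and return to the route at 15, which closes to 16 and dehydrates to 17 on gentle warming with catalytic PPTS.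

Step 9. After ionisation the ortho prenyl-ether oxygen may capture the benzylic cation (six-membered oxonium, loss of the prenyl cation, dihydroflavonol formation), the prenyl ether may shift under Lewis acid, or hydride may migrate instead of the aroyl group. The fallback builds the same formyl ketone without a cationic step and sets out from 9 and 4. NBS (CH2Cl2, −40 °C) should give 6-bromo-2,2-dimethyl-2H-chromen-7-ol F6, and EtOCH2Cl/i-Pr2NEt its ethoxymethyl ether, 6-bromo-7-(ethoxymethoxy)-2,2-dimethyl-2H-chromene F7. Pd-catalysed ketone α-arylation of 4 with F7 (Pd2(dba)3, XPhos, NaOt-Bu, toluene, 80 °C) would give the deoxybenzoin 1-{2,4-bis(ethoxymethoxy)-6-[(3-methylbut-2-en-1-yl)oxy]phenyl}-2-[7-(ethoxymethoxy)-2,2-dimethyl-2H-chromen-6-yl]ethan-1-one F8. Claisen formylation (HCO2Et, NaH, THF, then mild acid) returns to the route at 14.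

Step 8. Conjugate addition of hydroperoxide to the electron-rich, twisted enone may be slow, and the very acid-labile epoxide may open during work-up. The fallback makes the epoxy ketone by C–C bond formation instead of oxidation and sets out from 4. Enolisation (LiHMDS, THF, −78 °C) and chlorination with TsCl should give 2-chloro-1-{2,4-bis(ethoxymethoxy)-6-[(3-methylbut-2-en-1-yl)oxy]phenyl}ethan-1-one F9. Darzens condensation of F9 with 11 (NaOMe, MeOH/THF, 0 °C) gives the trans-epoxy ketone and returns to the route at 13.

**Further compounds**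
F1 | step 10 | 1-[2,4-bis(ethoxymethoxy)-6-hydroxy-3-(3-methylbut-2-en-1-yl)phenyl]ethan-1-one | CC(=O)c1c(O)cc(OCOCC)c(CC=C(C)C)c1OCOCC
F2 | step 10 | 1-[6-(allyloxy)-2,4-bis(ethoxymethoxy)-3-(3-methylbut-2-en-1-yl)phenyl]ethan-1-one | CC(=O)c1c(OCC=C)cc(OCOCC)c(CC=C(C)C)c1OCOCC
F3 | step 10 | (E)-chalcone from F2 and 11 | CCOCOc1cc2OC(C)(C)C=Cc2cc1/C=C/C(=O)c1c(OCC=C)cc(OCOCC)c(CC=C(C)C)c1OCOCC
F4 | step 10 | trans-epoxide of F3 (racemic; one enantiomer drawn) | O=C(c1c(OCC=C)cc(OCOCC)c(CC=C(C)C)c1OCOCC)[C@H]1O[C@@H]1c1cc2C=CC(C)(C)Oc2cc1OCOCC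
F5 | step 10 | 3-[6-(allyloxy)-2,4-bis(ethoxymethoxy)-3-(3-methylbut-2-en-1-yl)phenyl]-2-[7-(ethoxymethoxy)-2,2-dimethyl-2H-chromen-6-yl]-3-oxopropanal (racemic) | O=CC(c1cc2C=CC(C)(C)Oc2cc1OCOCC)C(=O)c1c(OCC=C)cc(OCOCC)c(CC=C(C)C)c1OCOCC
F6 | step 9 | 6-bromo-2,2-dimethyl-2H-chromen-7-ol | CC1(C)C=Cc2cc(Br)c(O)cc2O1
F7 | step 9 | 6-bromo-7-(ethoxymethoxy)-2,2-dimethyl-2H-chromene | CCOCOc1cc2OC(C)(C)C=Cc2cc1Br
F8 | step 9 | 1-{2,4-bis(ethoxymethoxy)-6-[(3-methylbut-2-en-1-yl)oxy]phenyl}-2-[7-(ethoxymethoxy)-2,2-dimethyl-2H-chromen-6-yl]ethan-1-one | CCOCOc1cc2OC(C)(C)C=Cc2cc1CC(=O)c1c(OCC=C(C)C)cc(OCOCC)cc1OCOCC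
F9 | step 8 | 2-chloro-1-{2,4-bis(ethoxymethoxy)-6-[(3-methylbut-2-en-1-yl)oxy]phenyl}ethan-1-one | O=C(CCl)c1c(OCC=C(C)C)cc(OCOCC)cc1OCOCC
A1 | direct plan | 3-iodo-5,7-bis(methoxymethoxy)-6-(3-methylbut-2-en-1-yl)-4H-chromen-4-one | COCOc1cc2occ(I)c(=O)c2c(OCOC)c1CC=C(C)C
A2 | direct plan | 2-[7-(methoxymethoxy)-2,2-dimethyl-2H-chromen-6-yl]-4,4,5,5-tetramethyl-1,3,2-dioxaborolane | COCOc1cc2OC(C)(C)C=Cc2cc1B1OC(C)(C)C(C)(C)O1
A3 | direct plan | tris(methoxymethyl) ether of Krausianone 2 | COCOc1cc2OC(C)(C)C=Cc2cc1-c1coc2cc(OCOC)c(CC=C(C)C)c(OCOC)c2c1=O
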